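**Retrosynthetic overview**

- Endgame: one fluoride step removes the temporary C5 ester (decarboxylative protonation sets C5) and both silyl ethers; before it, a Mitsunobu inversion at C1 installs the angelate, and before that the C1 oxygen is introduced by γ-hydroxylation (dienol ether, singlet oxygen).
- Key disconnection: the only ring (the cyclohex-2-enone, C1–C6) is opened across C2=C3 and C5–C6, giving an acyclic β-ketoester (C3–C4–C5, already carrying the C5 ester and the C3 CH2O carbon) and (E)-4-methylpent-2-enal (C2–C1–C6). The forward reaction is an amine-catalysed Michael addition/aldol condensation.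
- Enabling feature: the C4 ketone lies between C3 and C5. C3 is part of the ring enone C2=C3–C4=O (aldol-condensation retron, C2 a former aldehyde carbon). C5–C6 is the bond of the 1,5-dicarbonyl relationship between C4=O and C2 (Michael retron). The C5 oxygen plus a temporary C5 carboxylate make C5 the single acidic carbon.
- Stereochemistry: C6 comes from the catalyst in the key step; C1 from oxygen delivery anti to the isopropyl group followed by inversion; C5 from protonation anti to the isopropyl group.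
- The β-ketoester comes from 2-(trimethylsilyl)ethyl acetoacetate (dianion hydroxymethylation, chlorination, carboxylate displacement) and a silyl-protected 4-hydroxytiglic acid made by Wittig olefination of glycolaldehyde.

Key step: step 9

Remark: ring carbons are numbered as in the name of the target: C1 carries the angeloyloxy group, C2=C3 is the alkene (C3 carries CH2OH), C4 is the ketone, C5 carries the 4-hydroxytigloyloxy group, C6 carries the isopropyl group. All intermediates from the key step up to the last step are carried as mixtures of the two epimers at C5 ("RS" in the names); both should give the same final product.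

Step 1
Reactants: 1 glycolaldehyde (bought as its crystalline dimer, which reverts to the monomer on heating); 2 ethyl 2-(triphenyl-λ5-phosphanylidene)propanoate
Product: 3 ethyl (2E)-4-hydroxy-2-methylbut-2-enoate
Conditions: THF, reflux
Reagents that add atoms: none
Why: Wittig olefination with a stabilised α-methyl ylide should give the (E)-trisubstituted enoate, the ester trans to the CH2OH-bearing carbon.

Step 2
Reactants: 3 ethyl (2E)-4-hydroxy-2-methylbut-2-enoate
Product: 4 ethyl (2E)-4-[(tert-butyldiphenylsilyl)oxy]-2-methylbut-2-enoate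
Conditions: TBDPSCl, imidazole, DMF, 0 °C to rt
Reagents that add atoms: tert-butyl(chloro)diphenylsilane, CC(C)(C)[Si](Cl)(c1ccccc1)c1ccccc1
Why: Silyl ether formation on the primary alcohol; the TBDPS group should survive saponification, mild acid, photooxygenation and Mitsunobu conditions until step 13.

Step 3
Reactants: 4 ethyl (2E)-4-[(tert-butyldiphenylsilyl)oxy]-2-methylbut-2-enoate
Product: 5 (2E)-4-[(tert-butyldiphenylsilyl)oxy]-2-methylbut-2-enoic acid
Conditions: LiOH·H2O, THF/MeOH/H2O, rt; then 1 M HCl to pH 3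
Reagents that add atoms: lithium hydroxide, [Li+].[OH-]
Why: Ester saponification; the primary TBDPS ether and the (E)-alkene should be untouched by LiOH at room temperature.

Step 4
Reactants: 6 2-(trimethylsilyl)ethanol; 7 2,2,6-trimethyl-4H-1,3-dioxin-4-one
Product: 8 2-(trimethylsilyl)ethyl 3-oxobutanoate
Conditions: xylene, 140 °C, acetone distilled off
Reagents that add atoms: none
Why: Thermal retro-[4+2] fragmentation of the dioxinone gives acetylketene, which the alcohol traps (acetoacetylation); the ester chosen is stable to acid and base and is cleaved only by fluoride.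

Step 5
Reactants: 8 2-(trimethylsilyl)ethyl 3-oxobutanoate
Product: 9 2-(trimethylsilyl)ethyl 5-hydroxy-3-oxopentanoate
Conditions: NaH, THF, 0 °C; n-BuLi, −10 °C; HCHO (gas, from heated paraformaldehyde), −78 °C; aq. HCl
Reagents that add atoms: formaldehyde, C=O
Why: The β-ketoester dianion reacts at its terminal, more basic carbon in an aldol addition to formaldehyde, which adds the future hydroxymethyl carbon on C3.

Step 6
Reactants: 9 2-(trimethylsilyl)ethyl 5-hydroxy-3-oxopentanoate
Product: 10 2-(trimethylsilyl)ethyl 5-[(tert-butyldiphenylsilyl)oxy]-3-oxopentanoate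
Conditions: TBDPSCl, imidazole, CH2Cl2, 0 °C
Reagents that add atoms: tert-butyl(chloro)diphenylsilane, CC(C)(C)[Si](Cl)(c1ccccc1)c1ccccc1
Why: Silyl ether formation on the primary alcohol, done at once so that the δ-hydroxy-β-ketoester cannot lactonise.

Step 7
Reactants: 10 2-(trimethylsilyl)ethyl 5-[(tert-butyldiphenylsilyl)oxy]-3-oxopentanoate
Product: 11 2-(trimethylsilyl)ethyl 5-[(tert-butyldiphenylsilyl)oxy]-2-chloro-3-oxopentanoate (racemic)
Conditions: SO2Cl2 (1.0 equiv), CH2Cl2, 0 °C
Reagents that add atoms: sulfuryl chloride, O=S(=O)(Cl)Cl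
Why: Electrophilic α-chlorination of the β-ketoester enol occurs at the carbon between the two carbonyl groups, the future C5.

Step 8
Reactants: 11 2-(trimethylsilyl)ethyl 5-[(tert-butyldiphenylsilyl)oxy]-2-chloro-3-oxopentanoate; 5 (2E)-4-[(tert-butyldiphenylsilyl)oxy]-2-methylbut-2-enoic acid
Product: 12 2-(trimethylsilyl)ethyl 5-[(tert-butyldiphenylsilyl)oxy]-2-{[(2E)-4-[(tert-butyldiphenylsilyl)oxy]-2-methylbut-2-enoyl]oxy}-3-oxopentanoate (racemic)
Conditions: Cs2CO3 (0.55 equiv, premixed with 5), DMF, 0 °C to rt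
Reagents that add atoms: none
Why: SN2 displacement of the doubly activated α-chloride by the cesium carboxylate (carboxylate alkylation) makes the C5–O ester bond of the target before the ring exists.

Step 9
Reactants: 12 2-(trimethylsilyl)ethyl 5-[(tert-butyldiphenylsilyl)oxy]-2-{[(2E)-4-[(tert-butyldiphenylsilyl)oxy]-2-methylbut-2-enoyl]oxy}-3-oxopentanoate; 13 (2E)-4-methylpent-2-enal
Product: 15 2-(trimethylsilyl)ethyl (1RS,6R)-1-{[(2E)-4-[(tert-butyldiphenylsilyl)oxy]-2-methylbut-2-enoyl]oxy}-3-{[(tert-butyldiphenylsilyl)oxy]methyl}-2-oxo-6-(propan-2-yl)cyclohex-3-ene-1-carboxylate, via keto aldehyde 14 (not isolated)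
Conditions: (R)-2-{bis[3,5-bis(trifluoromethyl)phenyl][(trimethylsilyl)oxy]methyl}pyrrolidine (10 mol %), PhCO2H (10 mol %), toluene, rt; then TsOH·H2O (20 mol %), 40 °C
Reagents that add atoms: none
Why: The diarylprolinol silyl ether condenses with enal 13 to an E-iminium ion whose β-carbon (C6) is attacked by the enol of β-ketoester 12 through its only doubly activated carbon (C5), and hydrolysis of the enamine releases keto aldehyde 14; TsOH then enolises the C4 ketone towards C3 (C5 is fully substituted), the enol adds to the C2 aldehyde and loss of water gives the conjugated C2=C3 bond. The closest known reaction type is the organocatalytic Michael addition/aldol condensation of β-ketoesters with enals to 5-substituted cyclohex-2-enones (a formal carbo-[3+3] annulation). The six-membered ring closes by a 6-(enolendo)-exo-trig aldol addition followed by dehydration. C6 is set by the catalyst, whose diaryl(silyloxy)methyl group shields one face of the iminium ion; the (R)-catalyst should expose the face that gives (6R), while C5 forms as both epimers, which is harmless because this centre is set anew in step 13. The step needs 1,4- over 1,2-addition (secured by iminium activation and a soft, stabilised nucleophile), attack through C5 and not C3 (secured by the temporary ester and the acyloxy group, which make C5–H by far the most acidic), and aldol closure without loss of the β-silyloxy group (secured by mild acid and the fast six-ring closure).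

Step 10
Reactants: 15 the cyclohexenone from step 9
Product: 16 2-(trimethylsilyl)ethyl (1RS,6S)-1-{[(2E)-4-[(tert-butyldiphenylsilyl)oxy]-2-methylbut-2-enoyl]oxy}-3-{[(tert-butyldiphenylsilyl)oxy]methyl}-6-(propan-2-yl)-2-[(trimethylsilyl)oxy]cyclohexa-2,4-diene-1-carboxylate
Conditions: TMSOTf, Et3N, CH2Cl2, 0 °C
Reagents that add atoms: trimethylsilyl trifluoromethanesulfonate, C[Si](C)(C)OS(=O)(=O)C(F)(F)F
Why: Soft enolisation (silyl triflate/amine); because C5 has no hydrogen, only γ-deprotonation at C1 is possible and the linear 2-silyloxy-1,3-diene should form.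

Step 11
Reactants: 16 the silyl dienol ether from step 10
Product: 19 2-(trimethylsilyl)ethyl (1RS,5R,6S)-1-{[(2E)-4-[(tert-butyldiphenylsilyl)oxy]-2-methylbut-2-enoyl]oxy}-3-{[(tert-butyldiphenylsilyl)oxy]methyl}-5-hydroxy-2-oxo-6-(propan-2-yl)cyclohex-3-ene-1-carboxylate, via endoperoxide 17 (not isolated), via hydroperoxide 18 (not isolated)
Conditions: O2, hν, 5,10,15,20-tetraphenylporphyrin (cat.), CH2Cl2, −78 °C; MeOH; then PPh3, −78 °C to rt
Reagents that add atoms: dioxygen (as singlet oxygen), O=O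
Why: [4+2] cycloaddition of singlet oxygen to the cisoid silyloxydiene gives the endoperoxide, which collapses on methanolysis to the γ-hydroperoxy enone and is reduced by PPh3 (overall γ-hydroxylation); oxygen should add to the diene face opposite to the C6 isopropyl group, so the new C1–O bond is trans to isopropyl.

Step 12
Reactants: 19 the γ-hydroxy enone from step 11; 20 angelic acid, (2Z)-2-methylbut-2-enoic acid
Product: 21 2-(trimethylsilyl)ethyl (1RS,5S,6S)-1-{[(2E)-4-[(tert-butyldiphenylsilyl)oxy]-2-methylbut-2-enoyl]oxy}-3-{[(tert-butyldiphenylsilyl)oxy]methyl}-5-{[(2Z)-2-methylbut-2-enoyl]oxy}-2-oxo-6-(propan-2-yl)cyclohex-3-ene-1-carboxylate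
Conditions: PPh3, DIAD, toluene, 0 °C to rt
Reagents that add atoms: none
Why: Mitsunobu esterification: SN2 displacement of the oxyphosphonium by angelate inverts C1 and places the ester cis to the isopropyl group (as in the known inversion of menthol to neomenthyl esters), and the neutral conditions should not isomerise the (Z)-alkene of the angelate.

Step 13
Reactants: 21 the angelate from step 12
Product: 23 (1S,5S,6S)-5-{[(2E)-4-hydroxy-2-methylbut-2-enoyl]oxy}-3-(hydroxymethyl)-4-oxo-6-(propan-2-yl)cyclohex-2-en-1-yl (2Z)-2-methylbut-2-enoate, via keto acid 22 (not isolated)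
Conditions: Bu4NF/AcOH (1:1, 4 equiv), THF, 0 °C to rt
Reagents that add atoms: none
Why: Fluoride cleaves the 2-(trimethylsilyl)ethyl ester by β-elimination and removes both TBDPS ethers (desilylation); the β-keto acid loses CO2 and the resulting enol, the same for both C5 epimers, should be protonated at C5 from the face opposite to the isopropyl and angeloyloxy groups (decarboxylative protonation), which gives the all-cis (5S) centre.

**Compound list**

1 | glycolaldehyde (hydroxyacetaldehyde, bought as its dimer) | OCC=O | starting material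
2 | ethyl 2-(triphenyl-λ5-phosphanylidene)propanoate | CCOC(=O)C(C)=P(c1ccccc1)(c1ccccc1)c1ccccc1 | starting material
3 | ethyl (2E)-4-hydroxy-2-methylbut-2-enoate | CCOC(=O)/C(C)=C/CO | intermediate
4 | ethyl (2E)-4-[(tert-butyldiphenylsilyl)oxy]-2-methylbut-2-enoate | CCOC(=O)/C(C)=C/CO[Si](c1ccccc1)(c1ccccc1)C(C)(C)C | intermediate
5 | (2E)-4-[(tert-butyldiphenylsilyl)oxy]-2-methylbut-2-enoic acid | OC(=O)/C(C)=C/CO[Si](c1ccccc1)(c1ccccc1)C(C)(C)C | intermediate
6 | 2-(trimethylsilyl)ethanol | C[Si](C)(C)CCO | starting material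
7 | 2,2,6-trimethyl-4H-1,3-dioxin-4-one | CC1=CC(=O)OC(C)(C)O1 | starting material
8 | 2-(trimethylsilyl)ethyl 3-oxobutanoate | CC(=O)CC(=O)OCC[Si](C)(C)C | intermediate
9 | 2-(trimethylsilyl)ethyl 5-hydroxy-3-oxopentanoate | OCCC(=O)CC(=O)OCC[Si](C)(C)C | intermediate
10 | 2-(trimethylsilyl)ethyl 5-[(tert-butyldiphenylsilyl)oxy]-3-oxopentanoate | CC(C)(C)[Si](c1ccccc1)(c1ccccc1)OCCC(=O)CC(=O)OCC[Si](C)(C)C | intermediate
11 | 2-(trimethylsilyl)ethyl 5-[(tert-butyldiphenylsilyl)oxy]-2-chloro-3-oxopentanoate (racemic) | CC(C)(C)[Si](c1ccccc1)(c1ccccc1)OCCC(=O)C(Cl)C(=O)OCC[Si](C)(C)C | intermediate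
12 | 2-(trimethylsilyl)ethyl 5-[(tert-butyldiphenylsilyl)oxy]-2-{[(2E)-4-[(tert-butyldiphenylsilyl)oxy]-2-methylbut-2-enoyl]oxy}-3-oxopentanoate (racemic) | CC(C)(C)[Si](c1ccccc1)(c1ccccc1)OCCC(=O)C(OC(=O)/C(C)=C/CO[Si](c1ccccc1)(c1ccccc1)C(C)(C)C)C(=O)OCC[Si](C)(C)C | intermediate
13 | (2E)-4-methylpent-2-enal | CC(C)/C=C/C=O | starting material
14 | 2-(trimethylsilyl)ethyl (2RS,3R)-2-{3-[(tert-butyldiphenylsilyl)oxy]propanoyl}-2-{[(2E)-4-[(tert-butyldiphenylsilyl)oxy]-2-methylbut-2-enoyl]oxy}-5-oxo-3-(propan-2-yl)pentanoate | CC(C)(C)[Si](c1ccccc1)(c1ccccc1)OCCC(=O)C(OC(=O)/C(C)=C/CO[Si](c1ccccc1)(c1ccccc1)C(C)(C)C)(C(=O)OCC[Si](C)(C)C)[C@H](CC=O)C(C)C | intermediate (not isolated)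
15 | 2-(trimethylsilyl)ethyl (1RS,6R)-1-{[(2E)-4-[(tert-butyldiphenylsilyl)oxy]-2-methylbut-2-enoyl]oxy}-3-{[(tert-butyldiphenylsilyl)oxy]methyl}-2-oxo-6-(propan-2-yl)cyclohex-3-ene-1-carboxylate | C1C=C(CO[Si](c2ccccc2)(c2ccccc2)C(C)(C)C)C(=O)C(OC(=O)/C(C)=C/CO[Si](c2ccccc2)(c2ccccc2)C(C)(C)C)(C(=O)OCC[Si](C)(C)C)[C@H]1C(C)C | intermediate
16 | 2-(trimethylsilyl)ethyl (1RS,6S)-1-{[(2E)-4-[(tert-butyldiphenylsilyl)oxy]-2-methylbut-2-enoyl]oxy}-3-{[(tert-butyldiphenylsilyl)oxy]methyl}-6-(propan-2-yl)-2-[(trimethylsilyl)oxy]cyclohexa-2,4-diene-1-carboxylate | C1=CC(CO[Si](c2ccccc2)(c2ccccc2)C(C)(C)C)=C(O[Si](C)(C)C)C(OC(=O)/C(C)=C/CO[Si](c2ccccc2)(c2ccccc2)C(C)(C)C)(C(=O)OCC[Si](C)(C)C)[C@H]1C(C)C | intermediate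
17 | endoperoxide of 16: 2,3-dioxabicyclo[2.2.2]oct-5-ene with the O–O bridge from C1 to C4 on the ring face opposite to the isopropyl group and OSiMe3 on C4 | O2[C@@H]1C=C(CO[Si](c3ccccc3)(c3ccccc3)C(C)(C)C)[C@@](O2)(O[Si](C)(C)C)C(OC(=O)/C(C)=C/CO[Si](c3ccccc3)(c3ccccc3)C(C)(C)C)(C(=O)OCC[Si](C)(C)C)[C@H]1C(C)C | intermediate (not isolated)
18 | 2-(trimethylsilyl)ethyl (1RS,5R,6S)-1-{[(2E)-4-[(tert-butyldiphenylsilyl)oxy]-2-methylbut-2-enoyl]oxy}-3-{[(tert-butyldiphenylsilyl)oxy]methyl}-5-hydroperoxy-2-oxo-6-(propan-2-yl)cyclohex-3-ene-1-carboxylate | OO[C@@H]1C=C(CO[Si](c2ccccc2)(c2ccccc2)C(C)(C)C)C(=O)C(OC(=O)/C(C)=C/CO[Si](c2ccccc2)(c2ccccc2)C(C)(C)C)(C(=O)OCC[Si](C)(C)C)[C@H]1C(C)C | intermediate (not isolated)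
19 | 2-(trimethylsilyl)ethyl (1RS,5R,6S)-1-{[(2E)-4-[(tert-butyldiphenylsilyl)oxy]-2-methylbut-2-enoyl]oxy}-3-{[(tert-butyldiphenylsilyl)oxy]methyl}-5-hydroxy-2-oxo-6-(propan-2-yl)cyclohex-3-ene-1-carboxylate | O[C@@H]1C=C(CO[Si](c2ccccc2)(c2ccccc2)C(C)(C)C)C(=O)C(OC(=O)/C(C)=C/CO[Si](c2ccccc2)(c2ccccc2)C(C)(C)C)(C(=O)OCC[Si](C)(C)C)[C@H]1C(C)C | intermediate
20 | angelic acid, (2Z)-2-methylbut-2-enoic acid | C/C=C(/C)C(=O)O | starting material
21 | 2-(trimethylsilyl)ethyl (1RS,5S,6S)-1-{[(2E)-4-[(tert-butyldiphenylsilyl)oxy]-2-methylbut-2-enoyl]oxy}-3-{[(tert-butyldiphenylsilyl)oxy]methyl}-5-{[(2Z)-2-methylbut-2-enoyl]oxy}-2-oxo-6-(propan-2-yl)cyclohex-3-ene-1-carboxylate | C/C=C(/C)C(=O)O[C@H]1C=C(CO[Si](c2ccccc2)(c2ccccc2)C(C)(C)C)C(=O)C(OC(=O)/C(C)=C/CO[Si](c2ccccc2)(c2ccccc2)C(C)(C)C)(C(=O)OCC[Si](C)(C)C)[C@H]1C(C)C | intermediate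
22 | (1RS,5S,6S)-1-{[(2E)-4-hydroxy-2-methylbut-2-enoyl]oxy}-3-(hydroxymethyl)-5-{[(2Z)-2-methylbut-2-enoyl]oxy}-2-oxo-6-(propan-2-yl)cyclohex-3-ene-1-carboxylic acid | C/C=C(/C)C(=O)O[C@H]1C=C(CO)C(=O)C(OC(=O)/C(C)=C/CO)(C(=O)O)[C@H]1C(C)C | intermediate (not isolated)
23 | (1S,5S,6S)-5-{[(2E)-4-hydroxy-2-methylbut-2-enoyl]oxy}-3-(hydroxymethyl)-4-oxo-6-(propan-2-yl)cyclohex-2-en-1-yl (2Z)-2-methylbut-2-enoate | C/C=C(/C)C(=O)O[C@H]1C=C(CO)C(=O)[C@@H](OC(=O)/C(C)=C/CO)[C@H]1C(C)C | target

**Step count and risks**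

Total step count: 13. Longest linear sequence: 10 steps (steps 4 to 13).

Steps most likely to fail:

Step 9. The conjugate addition of the fully substituted, acyloxy-bearing C5 carbon to the β-branched iminium ion may be too slow, so that retro-Michael reaction, acyl transfer to the amine or loss of silanol during the acid-promoted aldol condensation take over. The fallback sets out from 10 and comes back at 15, and makes the C5–O bond after, not before, ring formation. The same amine-catalysed Michael addition/TsOH aldol condensation is run with the unsubstituted β-ketoester 10 and enal 13, the substrate class for which this annulation is established. This should give 2-(trimethylsilyl)ethyl (1RS,6R)-3-{[(tert-butyldiphenylsilyl)oxy]methyl}-2-oxo-6-(propan-2-yl)cyclohex-3-ene-1-carboxylate F1. Its β-ketoester carbon is hydroxylated with dimethyldioxirane (acetone, 0 °C) to the tertiary alcohol 2-(trimethylsilyl)ethyl (1RS,6R)-3-{[(tert-butyldiphenylsilyl)oxy]methyl}-1-hydroxy-2-oxo-6-(propan-2-yl)cyclohex-3-ene-1-carboxylate F2. Yamaguchi esterification of F2 with acid 5 (2,4,6-trichlorobenzoyl chloride, Et3N, then 4-(dimethylamino)pyridine, toluene) gives 15.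

Step 12. The activated allylic oxyphosphonium may eliminate to a dienone, or displacement at a carbinol carbon next to the isopropyl-bearing C6 may be too slow, so that little inverted ester forms. The fallback sets out from 16, comes back at 21, and replaces steps 11 and 12. Dienol ether 16 is brominated at C1 with N-bromosuccinimide (THF, −78 °C; bromine should enter anti to the isopropyl group) to give 2-(trimethylsilyl)ethyl (1RS,5R,6R)-5-bromo-1-{[(2E)-4-[(tert-butyldiphenylsilyl)oxy]-2-methylbut-2-enoyl]oxy}-3-{[(tert-butyldiphenylsilyl)oxy]methyl}-2-oxo-6-(propan-2-yl)cyclohex-3-ene-1-carboxylate F3. SN2 displacement of the bromide in F3 by the cesium salt of 20 (20, Cs2CO3, DMF, 0 °C) with inversion gives 21.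

Step 13. Protonation at C5 may show poor facial selectivity, and the new α-acyloxy ketone centre may epimerise or an acyl group may migrate while the fully deprotected product sits in basic fluoride. The fallback sets out from 19 and comes back at 23; it sets C5 on a protected intermediate and ends under acidic conditions. Bu4NF/AcOH (1.1 equiv, THF, −20 °C) should cleave only the 2-(trimethylsilyl)ethyl ester, and decarboxylation gives (1S,5R,6S)-3-{[(tert-butyldiphenylsilyl)oxy]methyl}-5-hydroxy-2-oxo-6-(propan-2-yl)cyclohex-3-en-1-yl (2E)-4-[(tert-butyldiphenylsilyl)oxy]-2-methylbut-2-enoate F4, whose C5 epimers can be separated at this stage. Mitsunobu reaction of F4 with 20 (PPh3, DIAD) gives (1S,5S,6S)-3-{[(tert-butyldiphenylsilyl)oxy]methyl}-5-{[(2E)-4-[(tert-butyldiphenylsilyl)oxy]-2-methylbut-2-enoyl]oxy}-4-oxo-6-(propan-2-yl)cyclohex-2-en-1-yl (2Z)-2-methylbut-2-enoate F5. HF·pyridine (THF/pyridine, 0 °C) then removes both silyl ethers from F5 to give 23.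

**Further compounds**

F1 | step 9 | 2-(trimethylsilyl)ethyl (1RS,6R)-3-{[(tert-butyldiphenylsilyl)oxy]methyl}-2-oxo-6-(propan-2-yl)cyclohex-3-ene-1-carboxylate | C1C=C(CO[Si](c2ccccc2)(c2ccccc2)C(C)(C)C)C(=O)C(C(=O)OCC[Si](C)(C)C)[C@H]1C(C)C
F2 | step 9 | 2-(trimethylsilyl)ethyl (1RS,6R)-3-{[(tert-butyldiphenylsilyl)oxy]methyl}-1-hydroxy-2-oxo-6-(propan-2-yl)cyclohex-3-ene-1-carboxylate | C1C=C(CO[Si](c2ccccc2)(c2ccccc2)C(C)(C)C)C(=O)C(O)(C(=O)OCC[Si](C)(C)C)[C@H]1C(C)C
F3 | step 12 | 2-(trimethylsilyl)ethyl (1RS,5R,6R)-5-bromo-1-{[(2E)-4-[(tert-butyldiphenylsilyl)oxy]-2-methylbut-2-enoyl]oxy}-3-{[(tert-butyldiphenylsilyl)oxy]methyl}-2-oxo-6-(propan-2-yl)cyclohex-3-ene-1-carboxylate | Br[C@@H]1C=C(CO[Si](c2ccccc2)(c2ccccc2)C(C)(C)C)C(=O)C(OC(=O)/C(C)=C/CO[Si](c2ccccc2)(c2ccccc2)C(C)(C)C)(C(=O)OCC[Si](C)(C)C)[C@H]1C(C)C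
F4 | step 13 | (1S,5R,6S)-3-{[(tert-butyldiphenylsilyl)oxy]methyl}-5-hydroxy-2-oxo-6-(propan-2-yl)cyclohex-3-en-1-yl (2E)-4-[(tert-butyldiphenylsilyl)oxy]-2-methylbut-2-enoate | O[C@@H]1C=C(CO[Si](c2ccccc2)(c2ccccc2)C(C)(C)C)C(=O)[C@@H](OC(=O)/C(C)=C/CO[Si](c2ccccc2)(c2ccccc2)C(C)(C)C)[C@H]1C(C)C
F5 | step 13 | (1S,5S,6S)-3-{[(tert-butyldiphenylsilyl)oxy]methyl}-5-{[(2E)-4-[(tert-butyldiphenylsilyl)oxy]-2-methylbut-2-enoyl]oxy}-4-oxo-6-(propan-2-yl)cyclohex-2-en-1-yl (2Z)-2-methylbut-2-enoate | C/C=C(/C)C(=O)O[C@H]1C=C(CO[Si](c2ccccc2)(c2ccccc2)C(C)(C)C)C(=O)[C@@H](OC(=O)/C(C)=C/CO[Si](c2ccccc2)(c2ccccc2)C(C)(C)C)[C@H]1C(C)C
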